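(The readings stem from a simulated flask for an exercise, noise included.)

**Two runs.** The constants are hidden, yet you can go without them: the blue run stood at 75 °C, the ochre run at 90 °C, and elm's rise is 15 K, so these two runs already show a rise of that size, though from a lower temperature than elm's.

| flask | substrate | reagent | temperature | remark | time |
|---|---|---|---|---|---|
| ochre | 1.9 M | 2.28 M | 90 °C | the very flask that is asked about, followed so far |  |
| blue | 1.9 M | 2.28 M | 75 °C | run made earlier |  |
| flask | 1.9 M | 2.28 M | 90 °C |  | 6.0 min |

| run | time / min | target / % |
|---|---|---|
| ochre | 1.00 | 22.6 |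
| ochre | 2.00 | 32.1 |
| ochre | 3.00 | 34.1 |
| ochre | 4.00 | 36.2 |
| ochre | 5.00 | 37.1 |
| ochre | 6.00 | 38.2 |
| blue | 2.00 | 18.3 |
| blue | 4.00 | 31.8 |
| blue | 6.00 | 37.7 |
| blue | 8.00 | 40.7 |
| blue | 10.0 | 42.9 |
| blue | 12.0 | 43.8 |

(each reading ± 0.5 percentage points)

- maple: at 6.0 min take out 90% of the target then present, then wait 12 min
- elm: at 6.0 min raise the temperature by 15 K, then wait 12 min
- oak: change nothing and wait 12 min more

- target taken out counts as made
- the analysis behind the earlier runs scatters by 0.5 percentage points, standard deviation

- target, in percent of the substrate first charged, at 6.0 min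
- the remedy with the largest gain of target, or "none" below 2 percentage points (maple / elm / oak / none)
- target present, with what was taken out counted in, in percent of the substrate first charged, after maple
- target present, with what was taken out counted in, in percent of the substrate first charged, after oak

**Heat factor.** Ochre's first reading per minute over blue's gives 2.47. Call this the heat factor, the speed-up that one such rise brings.

**Reading off.** Ochre bends near 34.1% but keeps creeping, by 2 percentage points over its last 2.00 min, and stands at about 38.2%. Held for 12 min, that creep gives oak 12 points. Multiplied by the heat factor, it gives elm 30 points. I take the creep to ignore target taken out, so maple equals oak.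

**One number?** Not quite. Over the late stretches ochre outruns blue by a factor of 1.29, less than the heat factor, though these are small differences against a scatter of 0.5 points. Even that lower factor leaves elm at 15 points, more than oak. I commit to elm.

**The forecast.** It gives 38% now, 55.5% after maple and 40% after oak, and names maple: “Heating lowers the equilibrium, so elm gives no gain”.

**The result.** The flask holds 38.0%, and elm is best, gaining 22 points against 9.3 points for oak and 9.3 points for maple, which both end at 47.3%.

    reagent ⇌ dormant form (K = 11.0, k = 0.0130 s⁻¹, Ea = 107 kJ mol⁻¹, ΔH = −37.0 kJ mol⁻¹)
    substrate + reagent → intermediate + by-product (k = 0.00580 M⁻¹ s⁻¹, Ea = 68.0 kJ mol⁻¹)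
    intermediate → side product (k = 0.0190 s⁻¹, Ea = 94.0 kJ mol⁻¹)
    intermediate → target (k = 0.0510 s⁻¹, Ea = 87.0 kJ mol⁻¹)
    (constants at 90 °C)

Elm's gain over oak's is 2.40, beside a heat factor of 2.47. At 6.00 min the flask held 47.5% of its substrate but 3.52% of its reagent free, and target has no way back, which is kinetic rather than thermodynamic control. A repeat at 105 °C holds 46.7% at 6.00 min against this flask's 38.0%, a ratio of 1.23, less than the heat factor of 2.47.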